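**Plan**

Core numbering used below: C1 (methyl-bearing oxirane carbon), C2 and C3 (ester-bearing), C4 (side-chain-bearing), C5 (CH2), C6 (oxirane CH); side chain C1′ (=CH2) to C7′.

- Retrosynthesis: the two angelates and the oxirane come off last (to a cis-diol methylcyclohexene). The side chain is cut at C3′–C4′ (allylation, then cross-metathesis) and at the exo-methylene (aldehyde α-methylenation) back to a CH2CH2O arm. The C1 methyl goes back to a C1 ketone. The carbocycle is then cut at C5–C6 and C2–C3 together.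
- Enabling feature: in the cyclohexane ring, C1 is a latent ketone carbon flanked by its two α-carbons C6 and C2, and C4 is the α-carbon of a latent acrolein whose β-CH2 is C5 and whose formyl carbon is the carbinol C3. A 4-(benzyloxy)acetoacetate (1,3-dinucleophile) and a 2-substituted acrolein (1,3-dielectrophile) therefore close the ring by Michael addition (C5–C6) and aldol addition (C2–C3).
- Forward order: the (3+3) annulation builds the six-membered carbocycle; decarboxylation, acetonide formation and enol triflate/methylation give the methylcyclohexene; the side chain is grown; the oxirane ring is closed in the penultimate step; the angelates go on last.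
- Stereochemistry: C2, C3 and C4 (all-cis) come from the L-proline-mediated aldol closure with dynamic resolution of the α-formyl centre. C3′ comes from reagent-controlled Brown allylation. C1 and C6 come from hydroxyl-directed epoxidation. The Z-esters come from angelic acid itself.

Key step: step 3

Assumption: the facial sense of the L-proline aldol closure in step 3 is taken to follow the Hajos–Parrish/Houk–List enamine model; D-proline would be substituted, with no other change, if the antipodal series were to form.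

**Route**

Step 1
Reactants: 1 4-[(tert-butyldimethylsilyl)oxy]butanal
Product: 2 4-[(tert-butyldimethylsilyl)oxy]-2-methylidenebutanal
Conditions: 37% aq. HCHO, pyrrolidine (10 mol%), EtCO2H (10 mol%), i-PrOH, 45 °C
Reagents that add atoms: formaldehyde, C=O
Why: Amine-catalysed Mannich condensation/elimination (α-methylenation of an aldehyde) should install the methylene next to the formyl group; no stereocentre is formed.

Step 2
Reactants: 3 ethyl 4-(benzyloxy)-3-oxobutanoate
Product: 4 benzyl 4-(benzyloxy)-3-oxobutanoate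
Conditions: BnOH (1.5 equiv), DMAP (10 mol%), toluene, 110 °C, EtOH distilled off
Reagents that add atoms: benzyl alcohol, OCc1ccccc1
Why: β-Keto esters transesterify readily (DMAP-catalysed, via the acylketene) and removal of ethanol drives the exchange; the benzyl ester lets ester and ether be cleaved together in step 4.

Step 3
Reactants: 2 4-[(tert-butyldimethylsilyl)oxy]-2-methylidenebutanal; 4 benzyl 4-(benzyloxy)-3-oxobutanoate
Product: 6 benzyl (3R,4R,5S)-3-(benzyloxy)-5-{2-[(tert-butyldimethylsilyl)oxy]ethyl}-4-hydroxy-2-oxocyclohexane-1-carboxylate (all-cis at C3, C4, C5; C1 epimers/enol), via Michael adduct 5 (not isolated)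
Conditions: L-proline (30 mol%), DMSO, 25 °C
Reagents that add atoms: none
Why: The proline-derived iminium ion of enal 2 accepts the doubly activated C–H of 4 at its unsubstituted β-CH2 to give keto aldehyde 5, and the cross-conjugated enamine formed from the ketone of 5 toward the benzyloxy-bearing carbon then adds to the formyl group, so the C5–C6 and C2–C3 bonds of the target ring arise in one flask. The closest known reaction types are the amine-catalysed Michael/aldol (3+3) annulation of β-keto esters with enals and the proline-mediated Hajos–Parrish ketol closure. The carbocycle closes in the 6-(enolendo)-exo-trig mode through a chair-like transition state. The carbinol centre is set by the Houk–List arrangement, in which the proline carboxylic acid hydrogen-bonds to the formyl oxygen and places it axial on the face fixed by L-proline; the side-arm centre is set by dynamic kinetic resolution, since the α-formyl methine epimerises through the aldehyde enamine and cyclises with the arm equatorial; the benzyloxy centre should end equatorial (cis to the hydroxyl) and stays correctable because it is α to the ketone. The step needs 1,4- over 1,2-addition, which the unhindered methylene terminus and the α-branched carbonyl of 2 favour, and closure through the γ-carbon only, which is secured because attack by the activated carbon would give a cyclobutane. Dehydration of the ketol should be avoided by the near-neutral medium at 25 °C.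

Step 4
Reactants: 6 benzyl (3R,4R,5S)-3-(benzyloxy)-5-{2-[(tert-butyldimethylsilyl)oxy]ethyl}-4-hydroxy-2-oxocyclohexane-1-carboxylate
Product: 8 (2R,3R,4S)-4-{2-[(tert-butyldimethylsilyl)oxy]ethyl}-2,3-dihydroxycyclohexan-1-one, via keto acid 7 (not isolated)
Conditions: H2 (1 atm), Pd/C (10%), EtOAc, 23 °C; then 40 °C
Reagents that add atoms: none
Why: Hydrogenolysis should cleave both benzyl groups, and the liberated β-keto acid loses CO2 on gentle warming, removing the activating carboxyl group tracelessly; the silyl ether and the three stereocentres are untouched in the neutral medium.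

Step 5
Reactants: 8 (2R,3R,4S)-4-{2-[(tert-butyldimethylsilyl)oxy]ethyl}-2,3-dihydroxycyclohexan-1-one
Product: 9 (3aR,7S,7aR)-7-{2-[(tert-butyldimethylsilyl)oxy]ethyl}-2,2-dimethylhexahydro-1,3-benzodioxol-4-one (cis-fused acetonide)
Conditions: Me2C(OMe)2, PPTS (10 mol%), acetone, 23 °C
Reagents that add atoms: 2,2-dimethoxypropane, COC(C)(C)OC
Why: Acid-catalysed transketalisation should give the cis-fused dioxolane of the cis-diol, which also funnels the epimerisable α-oxygenated centre into the cis series (thermodynamic acetonide formation).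

Step 6
Reactants: 9 (3aR,7S,7aR)-7-{2-[(tert-butyldimethylsilyl)oxy]ethyl}-2,2-dimethylhexahydro-1,3-benzodioxol-4-one
Product: 11 (3aR,7S,7aR)-7-{2-[(tert-butyldimethylsilyl)oxy]ethyl}-2,2-dimethyl-3a,6,7,7a-tetrahydro-1,3-benzodioxol-4-yl trifluoromethanesulfonate, via lithium enolate 10 (not isolated)
Conditions: LiN(i-Pr)2, THF, −78 °C; then PhNTf2, −78 to 0 °C
Reagents that add atoms: N-phenylbis(trifluoromethanesulfonimide), O=S(=O)(N(c1ccccc1)S(=O)(=O)C(F)(F)F)C(F)(F)F
Why: Kinetic deprotonation by the hindered amide should occur at the unhindered CH2 and not at the alkoxy-bearing methine, and O-triflation fixes the double bond between the future C6 and C1 (regioselective enol triflate formation).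

Step 7
Reactants: 11 (3aR,7S,7aR)-7-{2-[(tert-butyldimethylsilyl)oxy]ethyl}-2,2-dimethyl-3a,6,7,7a-tetrahydro-1,3-benzodioxol-4-yl trifluoromethanesulfonate
Product: 12 tert-butyldimethyl{2-[(3aS,7S,7aR)-2,2,4-trimethyl-3a,6,7,7a-tetrahydro-1,3-benzodioxol-7-yl]ethoxy}silane
Conditions: MeMgBr, Fe(acac)3 (5 mol%), THF/NMP, −30 °C
Reagents that add atoms: methylmagnesium bromide, C[Mg]Br
Why: Iron-catalysed cross-coupling of an alkenyl triflate with a methyl Grignard reagent should replace the triflate by methyl without moving the double bond; silyl ether and ketal are inert.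

Step 8
Reactants: 12 tert-butyldimethyl{2-[(3aS,7S,7aR)-2,2,4-trimethyl-3a,6,7,7a-tetrahydro-1,3-benzodioxol-7-yl]ethoxy}silane
Product: 13 2-[(3aS,7S,7aR)-2,2,4-trimethyl-3a,6,7,7a-tetrahydro-1,3-benzodioxol-7-yl]ethan-1-ol
Conditions: Bu4NF, THF, 0 to 23 °C
Reagents that add atoms: none
Why: Fluoride-mediated desilylation should free the primary alcohol while the acetonide stays in place.

Step 9
Reactants: 13 2-[(3aS,7S,7aR)-2,2,4-trimethyl-3a,6,7,7a-tetrahydro-1,3-benzodioxol-7-yl]ethan-1-ol
Product: 14 [(3aS,7S,7aR)-2,2,4-trimethyl-3a,6,7,7a-tetrahydro-1,3-benzodioxol-7-yl]acetaldehyde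
Conditions: TEMPO (10 mol%), PhI(OAc)2, CH2Cl2, 23 °C
Reagents that add atoms: none
Why: The oxoammonium oxidation should stop at the aldehyde and leave the trisubstituted alkene and the ketal alone.

Step 10
Reactants: 14 [(3aS,7S,7aR)-2,2,4-trimethyl-3a,6,7,7a-tetrahydro-1,3-benzodioxol-7-yl]acetaldehyde
Product: 15 2-[(3aS,7S,7aR)-2,2,4-trimethyl-3a,6,7,7a-tetrahydro-1,3-benzodioxol-7-yl]prop-2-enal
Conditions: 37% aq. HCHO, pyrrolidine (10 mol%), EtCO2H (10 mol%), i-PrOH, 45 °C
Reagents that add atoms: formaldehyde, C=O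
Why: The same Mannich/elimination α-methylenation as in step 1 should create the exo-methylene (C1′=C2′); the ring stereocentre β to the aldehyde is not enolisable.

Step 11
Reactants: 15 2-[(3aS,7S,7aR)-2,2,4-trimethyl-3a,6,7,7a-tetrahydro-1,3-benzodioxol-7-yl]prop-2-enal
Product: 17 (3S)-2-[(3aS,7S,7aR)-2,2,4-trimethyl-3a,6,7,7a-tetrahydro-1,3-benzodioxol-7-yl]hexa-1,5-dien-3-ol, via borinate 16 (not isolated)
Conditions: (−)-Ipc2B(allyl) [the reagent derived from (+)-α-pinene], Et2O, −78 °C; then 3 M NaOH, 30% H2O2, 0 to 23 °C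
Reagents that add atoms: (−)-B-allyldiisopinocampheylborane, C=CCB([C@@H]1C[C@@H]2C[C@H]([C@H]1C)C2(C)C)[C@@H]1C[C@@H]2C[C@H]([C@H]1C)C2(C)C
Why: Brown allylboration through a closed chair transition state should add allyl to the Si face of the enal carbonyl under reagent control, giving the (S)-carbinol by 1,2-addition only.

Step 12
Reactants: 17 (3S)-2-[(3aS,7S,7aR)-2,2,4-trimethyl-3a,6,7,7a-tetrahydro-1,3-benzodioxol-7-yl]hexa-1,5-dien-3-ol
Product: 18 (3S)-2-[(3aS,7S,7aR)-2,2,4-trimethyl-3a,6,7,7a-tetrahydro-1,3-benzodioxol-7-yl]hexa-1,5-dien-3-yl acetate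
Conditions: Ac2O, pyridine, DMAP (5 mol%), CH2Cl2, 23 °C
Reagents that add atoms: acetic anhydride, CC(=O)OC(C)=O
Why: Standard acylation of the secondary allylic alcohol installs the side-chain acetate, so that only the ring hydroxyls can later direct the epoxidation.

Step 13
Reactants: 18 (3S)-2-[(3aS,7S,7aR)-2,2,4-trimethyl-3a,6,7,7a-tetrahydro-1,3-benzodioxol-7-yl]hexa-1,5-dien-3-yl acetate
Product: 19 (3S)-6-methyl-2-[(3aS,7S,7aR)-2,2,4-trimethyl-3a,6,7,7a-tetrahydro-1,3-benzodioxol-7-yl]hepta-1,5-dien-3-yl acetate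
Conditions: 2-methylbut-2-ene (excess), second-generation Grubbs catalyst (5 mol%), CH2Cl2, 40 °C
Reagents that add atoms: 2-methylbut-2-ene, CC=C(C)C
Why: Olefin cross-metathesis of the monosubstituted alkene with excess 2-methylbut-2-ene should install the prenyl terminus; the 1,1-disubstituted and ring trisubstituted alkenes are too hindered to take part.

Step 14
Reactants: 19 (3S)-6-methyl-2-[(3aS,7S,7aR)-2,2,4-trimethyl-3a,6,7,7a-tetrahydro-1,3-benzodioxol-7-yl]hepta-1,5-dien-3-yl acetate
Product: 20 (3S)-2-[(1S,5S,6R)-5,6-dihydroxy-4-methylcyclohex-3-en-1-yl]-6-methylhepta-1,5-dien-3-yl acetate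
Conditions: AcOH/H2O (4:1), 40 °C
Reagents that add atoms: none
Why: Mild aqueous acid should hydrolyse the isopropylidene ketal while the acetate and the alkenes survive.

Step 15
Reactants: 20 (3S)-2-[(1S,5S,6R)-5,6-dihydroxy-4-methylcyclohex-3-en-1-yl]-6-methylhepta-1,5-dien-3-yl acetate
Product: 21 (3S)-2-[(1R,2R,3R,4S,6S)-2,3-dihydroxy-1-methyl-7-oxabicyclo[4.1.0]heptan-4-yl]-6-methylhepta-1,5-dien-3-yl acetate
Conditions: VO(acac)2 (5 mol%), t-BuOOH (in decane), CH2Cl2, 0 to 23 °C
Reagents that add atoms: tert-butyl hydroperoxide, CC(C)(C)OO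
Why: Hydroxyl-directed epoxidation (Sharpless–Michaelson type) should deliver oxygen from the vanadate of the allylic C2 hydroxyl to the same face, giving the oxirane cis to both hydroxyls and leaving the side-chain alkenes, which carry no free hydroxyl, untouched.

Step 16
Reactants: 21 (3S)-2-[(1R,2R,3R,4S,6S)-2,3-dihydroxy-1-methyl-7-oxabicyclo[4.1.0]heptan-4-yl]-6-methylhepta-1,5-dien-3-yl acetate
Product: 22 (1S,2R,3R,4S,6S)-4-[(3S)-3-(acetyloxy)-6-methylhepta-1,5-dien-2-yl]-1-methyl-7-oxabicyclo[4.1.0]heptane-2,3-diyl bis[(2Z)-2-methylbut-2-enoate]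
Conditions: angelic acid, 2,4,6-trichlorobenzoyl chloride, Et3N, toluene, 23 °C; then 21, 80 °C
Reagents that add atoms: angelic acid [(2Z)-2-methylbut-2-enoic acid], C/C=C(/C)C(=O)O
Why: Acylation by the mixed angelic 2,4,6-trichlorobenzoic anhydride (Yamaguchi-type esterification without a nucleophilic catalyst) should esterify both secondary hydroxyls while avoiding the amine-induced Z-to-E isomerisation to the tiglate.

**Compound list**

1 | 4-[(tert-butyldimethylsilyl)oxy]butanal | O=CCCCO[Si](C)(C)C(C)(C)C | starting material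
2 | 4-[(tert-butyldimethylsilyl)oxy]-2-methylidenebutanal | C=C(C=O)CCO[Si](C)(C)C(C)(C)C | intermediate
3 | ethyl 4-(benzyloxy)-3-oxobutanoate | CCOC(=O)CC(=O)COCc1ccccc1 | starting material
4 | benzyl 4-(benzyloxy)-3-oxobutanoate | O=C(CC(=O)COCc1ccccc1)OCc1ccccc1 | intermediate
5 | benzyl 2-[(benzyloxy)acetyl]-6-[(tert-butyldimethylsilyl)oxy]-4-formylhexanoate (stereoisomer mixture; Michael adduct) | O=CC(CCO[Si](C)(C)C(C)(C)C)CC(C(=O)COCc1ccccc1)C(=O)OCc1ccccc1 | intermediate
6 | benzyl (3R,4R,5S)-3-(benzyloxy)-5-{2-[(tert-butyldimethylsilyl)oxy]ethyl}-4-hydroxy-2-oxocyclohexane-1-carboxylate (C1 epimers/enol) | CC(C)(C)[Si](C)(C)OCC[C@@H]1CC(C(=O)OCc2ccccc2)C(=O)[C@H](OCc2ccccc2)[C@@H]1O | intermediate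
7 | (3R,4R,5S)-5-{2-[(tert-butyldimethylsilyl)oxy]ethyl}-3,4-dihydroxy-2-oxocyclohexane-1-carboxylic acid | CC(C)(C)[Si](C)(C)OCC[C@@H]1CC(C(=O)O)C(=O)[C@H](O)[C@@H]1O | intermediate
8 | (2R,3R,4S)-4-{2-[(tert-butyldimethylsilyl)oxy]ethyl}-2,3-dihydroxycyclohexan-1-one | CC(C)(C)[Si](C)(C)OCC[C@@H]1CCC(=O)[C@H](O)[C@@H]1O | intermediate
9 | (3aR,7S,7aR)-7-{2-[(tert-butyldimethylsilyl)oxy]ethyl}-2,2-dimethylhexahydro-1,3-benzodioxol-4-one | CC(C)(C)[Si](C)(C)OCC[C@@H]1CCC(=O)[C@@H]2OC(C)(C)O[C@H]12 | intermediate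
10 | lithium (3aR,7S,7aR)-7-{2-[(tert-butyldimethylsilyl)oxy]ethyl}-2,2-dimethyl-3a,6,7,7a-tetrahydro-1,3-benzodioxol-4-olate (lithium enolate) | CC(C)(C)[Si](C)(C)OCC[C@@H]1CC=C(O[Li])[C@@H]2OC(C)(C)O[C@H]12 | intermediate
11 | (3aR,7S,7aR)-7-{2-[(tert-butyldimethylsilyl)oxy]ethyl}-2,2-dimethyl-3a,6,7,7a-tetrahydro-1,3-benzodioxol-4-yl trifluoromethanesulfonate | CC(C)(C)[Si](C)(C)OCC[C@@H]1CC=C(OS(=O)(=O)C(F)(F)F)[C@@H]2OC(C)(C)O[C@H]12 | intermediate
12 | tert-butyldimethyl{2-[(3aS,7S,7aR)-2,2,4-trimethyl-3a,6,7,7a-tetrahydro-1,3-benzodioxol-7-yl]ethoxy}silane | CC(C)(C)[Si](C)(C)OCC[C@@H]1CC=C(C)[C@@H]2OC(C)(C)O[C@H]12 | intermediate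
13 | 2-[(3aS,7S,7aR)-2,2,4-trimethyl-3a,6,7,7a-tetrahydro-1,3-benzodioxol-7-yl]ethan-1-ol | OCC[C@@H]1CC=C(C)[C@@H]2OC(C)(C)O[C@H]12 | intermediate
14 | [(3aS,7S,7aR)-2,2,4-trimethyl-3a,6,7,7a-tetrahydro-1,3-benzodioxol-7-yl]acetaldehyde | O=CC[C@@H]1CC=C(C)[C@@H]2OC(C)(C)O[C@H]12 | intermediate
15 | 2-[(3aS,7S,7aR)-2,2,4-trimethyl-3a,6,7,7a-tetrahydro-1,3-benzodioxol-7-yl]prop-2-enal | C=C(C=O)[C@@H]1CC=C(C)[C@@H]2OC(C)(C)O[C@H]12 | intermediate
16 | (3S)-2-[(3aS,7S,7aR)-2,2,4-trimethyl-3a,6,7,7a-tetrahydro-1,3-benzodioxol-7-yl]hexa-1,5-dien-3-yl diisopinocampheylborinate | C=C([C@H](CC=C)OB([C@@H]3C[C@@H]4C[C@H]([C@H]3C)C4(C)C)[C@@H]3C[C@@H]4C[C@H]([C@H]3C)C4(C)C)[C@@H]1CC=C(C)[C@@H]2OC(C)(C)O[C@H]12 | intermediate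
17 | (3S)-2-[(3aS,7S,7aR)-2,2,4-trimethyl-3a,6,7,7a-tetrahydro-1,3-benzodioxol-7-yl]hexa-1,5-dien-3-ol | C=C([C@H](CC=C)O)[C@@H]1CC=C(C)[C@@H]2OC(C)(C)O[C@H]12 | intermediate
18 | (3S)-2-[(3aS,7S,7aR)-2,2,4-trimethyl-3a,6,7,7a-tetrahydro-1,3-benzodioxol-7-yl]hexa-1,5-dien-3-yl acetate | C=C([C@H](CC=C)OC(C)=O)[C@@H]1CC=C(C)[C@@H]2OC(C)(C)O[C@H]12 | intermediate
19 | (3S)-6-methyl-2-[(3aS,7S,7aR)-2,2,4-trimethyl-3a,6,7,7a-tetrahydro-1,3-benzodioxol-7-yl]hepta-1,5-dien-3-yl acetate | C=C([C@H](CC=C(C)C)OC(C)=O)[C@@H]1CC=C(C)[C@@H]2OC(C)(C)O[C@H]12 | intermediate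
20 | (3S)-2-[(1S,5S,6R)-5,6-dihydroxy-4-methylcyclohex-3-en-1-yl]-6-methylhepta-1,5-dien-3-yl acetate | C=C([C@H](CC=C(C)C)OC(C)=O)[C@@H]1CC=C(C)[C@H](O)[C@@H]1O | intermediate
21 | (3S)-2-[(1R,2R,3R,4S,6S)-2,3-dihydroxy-1-methyl-7-oxabicyclo[4.1.0]heptan-4-yl]-6-methylhepta-1,5-dien-3-yl acetate | C=C([C@H](CC=C(C)C)OC(C)=O)[C@@H]1C[C@@H]2O[C@]2(C)[C@H](O)[C@@H]1O | intermediate
22 | (1S,2R,3R,4S,6S)-4-[(3S)-3-(acetyloxy)-6-methylhepta-1,5-dien-2-yl]-1-methyl-7-oxabicyclo[4.1.0]heptane-2,3-diyl bis[(2Z)-2-methylbut-2-enoate] | C=C([C@H](CC=C(C)C)OC(C)=O)[C@@H]1C[C@@H]2O[C@]2(C)[C@H](OC(=O)/C(C)=C\C)[C@@H]1OC(=O)/C(C)=C\C | target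

**Totals and risks**

Total step count: 16. Longest linear sequence: 15 steps (steps 1, 3–16 from 1; equally steps 2–16 from 3).

Steps most likely to fail:

1. Step 3. The γ-enamine of the β-keto ester may form too slowly, so that the aldol closure stalls or gives way to condensation and dehydration pathways, and control of the carbinol face may be incomplete. Fallback: the two bond formations are decoupled. Et3N-catalysed Michael addition of 4 to 2 gives 5, which is isolated. Hydrogenolysis (H2, Pd/C, EtOAc) removes both benzyl groups and the carboxyl group and gives 2-{2-[(tert-butyldimethylsilyl)oxy]ethyl}-6-hydroxy-5-oxohexanal F1. L-Proline in DMSO then closes the ring by the hydroxyacetone-type enamine aldol, in which the enamine forms toward the hydroxylated carbon and only that carbon can reach the aldehyde through a six-membered transition state. The route is rejoined at 8.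

2. Step 6. Enolisation may occur toward the alkoxy-bearing methine, with β-elimination of the ketal oxygen or formation of the regioisomeric triflate. Fallback: a Shapiro sequence from 9. Condensation with 2,4,6-triisopropylbenzenesulfonyl hydrazide gives the sulfonylhydrazone F2. n-BuLi (2.2 equiv, THF, −78 to 0 °C) generates the less substituted vinyllithium F3 with loss of dinitrogen and sulfinate. Quenching with MeI places the methyl group on the former carbonyl carbon and rejoins the route at 12, bypassing 11.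

3. Step 16. Z-to-E isomerisation to the tiglate, incomplete acylation of the hindered axial C3 hydroxyl, or opening of the oxirane under the heated acylation may occur. Fallback: the Z-alkenes are built on the ester in place. From 21, both hydroxyls are esterified with 2-[bis(2,2,2-trifluoroethoxy)phosphoryl]propanoic acid (EDC·HCl, DMAP, CH2Cl2, 0 °C) to give the bis(phosphonopropanoate) F4. A double Still–Gennari olefination with acetaldehyde (KN(SiMe3)2, 18-crown-6, THF, −78 °C) then forms both (Z)-2-methylbut-2-enoates and rejoins the route at 22.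

Further compounds
F1 | step 3 | 2-{2-[(tert-butyldimethylsilyl)oxy]ethyl}-6-hydroxy-5-oxohexanal | O=CC(CCO[Si](C)(C)C(C)(C)C)CCC(=O)CO
F2 | step 6 | 2,4,6-triisopropylbenzenesulfonylhydrazone of 9 | CC(C)(C)[Si](C)(C)OCC[C@@H]1CCC(=NNS(=O)(=O)c3c(C(C)C)cc(C(C)C)cc3C(C)C)[C@@H]2OC(C)(C)O[C@H]12
F3 | step 6 | [(3aS,7S,7aR)-7-{2-[(tert-butyldimethylsilyl)oxy]ethyl}-2,2-dimethyl-3a,6,7,7a-tetrahydro-1,3-benzodioxol-4-yl]lithium | CC(C)(C)[Si](C)(C)OCC[C@@H]1CC=C([Li])[C@@H]2OC(C)(C)O[C@H]12
F4 | step 16 | bis{2-[bis(2,2,2-trifluoroethoxy)phosphoryl]propanoate} of 21 (mixture at the two phosphonate α-carbons) | C=C([C@H](CC=C(C)C)OC(C)=O)[C@@H]1C[C@@H]2O[C@]2(C)[C@H](OC(=O)C(C)P(=O)(OCC(F)(F)F)OCC(F)(F)F)[C@@H]1OC(=O)C(C)P(=O)(OCC(F)(F)F)OCC(F)(F)F
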